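The chain is numbered C1 (benzylic carbon on guaiacyl ring A) to C7 (benzylic carbon on ring B). The route rests on cutting the C6–C7 bond: a ring B benzylmagnesium reagent adds to a C6 aldehyde whose C5 benzyloxy oxygen lies alpha to the carbonyl, so a five-membered magnesium chelate between O5 and the C6 carbonyl oxygen steers the attack. One operation therefore joins the two halves and sets C6 threo to C5. The precursor is the 3,5-syn bis(benzyl ether) aldehyde, in which C5 is the carbinol carbon of L-malate and C3 was set from C5 by a boron-templated syn reduction. A single hydrogenolysis then unveils the target.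

Key step: step 11

Remark: in the C1–C7 numbering used throughout, the target is (3S,5S,6S) with all three hydroxyls syn in the zigzag drawing; this equals (2S,3S,5S) in the systematic heptane-2,3,5-triol name.

Step 1
Reactants: 1 dimethyl L-malate [dimethyl (S)-2-hydroxybutanedioate]
Product: 2 methyl (S)-3,4-dihydroxybutanoate
Conditions: BH3·SMe2 (1.05 equiv), NaBH4 (5 mol %), THF, 0 °C → rt; then MeOH
Reagents that add atoms: none
Why: Hydroxyl-directed borane reduction of an alpha-hydroxy ester: borane bound at the malate hydroxyl delivers hydride intramolecularly (NaBH4-catalysed) to the neighbouring ester only, so the distal ester, which becomes C3, survives and the stereocenter, the future C5, is not touched.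

Step 2
Reactants: 2 methyl (S)-3,4-dihydroxybutanoate
Product: 3 methyl (S)-3-hydroxy-4-(trityloxy)butanoate
Conditions: TrCl (1.05 equiv), Et3N, DMAP (catalytic), CH2Cl2, 0 °C → rt
Reagents that add atoms: trityl chloride, ClC(c1ccccc1)(c1ccccc1)c1ccccc1
Why: Tritylation is an SN1-type etherification whose bulky triphenylmethyl cation reacts only at the primary hydroxyl, so the future C6 oxygen is masked with a base-stable, acid-labile group and the secondary hydroxyl stays free.

Step 3
Reactants: 3 methyl (S)-3-hydroxy-4-(trityloxy)butanoate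
Product: 4 (S)-3-hydroxy-N-methoxy-N-methyl-4-(trityloxy)butanamide
Conditions: MeNH(OMe)·HCl (2 equiv), i-PrMgCl (5 equiv), THF, −20 °C → 0 °C; aq NH4Cl
Reagents that add atoms: N,O-dimethylhydroxylamine hydrochloride, CNOC.Cl
Why: Weinreb amide formation by direct aminolysis of the ester with the chloromagnesium amide of N,O-dimethylhydroxylamine; the trityl ether is inert to base, the free hydroxyl is simply carried as its magnesium alkoxide at low temperature, and no bond at the stereocenter is made or broken.

Step 4
Reactants: 5 homovanillyl alcohol [4-(2-hydroxyethyl)-2-methoxyphenol]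
Product: 6 2-[4-(benzyloxy)-3-methoxyphenyl]ethanol
Conditions: BnBr (1.1 equiv), K2CO3, acetone, reflux
Reagents that add atoms: benzyl bromide, BrCc1ccccc1
Why: Williamson ether synthesis in which carbonate deprotonates only the phenol, so the phenoxide is benzylated chemoselectively in the presence of the primary aliphatic alcohol.

Step 5
Reactants: 6 2-[4-(benzyloxy)-3-methoxyphenyl]ethanol
Product: 7 1-(benzyloxy)-4-(2-bromoethyl)-2-methoxybenzene
Conditions: CBr4, PPh3, CH2Cl2, 0 °C → rt
Reagents that add atoms: carbon tetrabromide, BrC(Br)(Br)Br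
Why: Appel reaction: the primary hydroxyl is activated on phosphorus and displaced by bromide in an SN2 step under neutral conditions that leave both aryl ethers intact.

Step 6
Reactants: 4 (S)-3-hydroxy-N-methoxy-N-methyl-4-(trityloxy)butanamide; 7 1-(benzyloxy)-4-(2-bromoethyl)-2-methoxybenzene
Product: 9 (S)-1-[4-(benzyloxy)-3-methoxyphenyl]-5-hydroxy-6-(trityloxy)hexan-3-one, via 2-arylethylmagnesium bromide 8 (not isolated)
Conditions: 7 (2.6 equiv), Mg turnings (1,2-dibromoethane activation), THF, rt → 40 °C; then 4, THF, −20 °C → rt; aq NH4Cl, 0 °C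
Reagents that add atoms: none
Why: Weinreb ketone synthesis: one equivalent of the Grignard reagent deprotonates the hydroxyl, a second adds once to the N-methoxy-N-methylamide, and the carbonyl is released only on quench, so over-addition to a tertiary alcohol is not expected and the C5 stereocenter is untouched.

Step 7
Reactants: 9 (S)-1-[4-(benzyloxy)-3-methoxyphenyl]-5-hydroxy-6-(trityloxy)hexan-3-one
Product: 11 (3S,5S)-1-[4-(benzyloxy)-3-methoxyphenyl]-6-(trityloxy)hexane-3,5-diol, via diethylborinate chelate 10 (not isolated)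
Conditions: Et2BOMe (1.1 equiv), THF/MeOH (4:1), −78 °C; NaBH4 (1.2 equiv), −78 °C; pH 7 buffer, then MeOH co-evaporation
Reagents that add atoms: none
Why: Narasaka–Prasad reduction: boron links the C5 oxygen and the C3 carbonyl oxygen in a six-membered chelate, and borohydride attacks C3 axially from outside on the face that leads to a chair-like boronate, so the new C3 hydroxyl is set syn to the C5 hydroxyl, (3S) from (5S), by 1,3-induction.

Step 8
Reactants: 11 (3S,5S)-1-[4-(benzyloxy)-3-methoxyphenyl]-6-(trityloxy)hexane-3,5-diol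
Product: 12 1-(benzyloxy)-4-[(3S,5S)-3,5-bis(benzyloxy)-6-(trityloxy)hexyl]-2-methoxybenzene
Conditions: NaH (3 equiv), BnBr (2.6 equiv), n-Bu4NI (catalytic), THF, 0 °C → 40 °C
Reagents that add atoms: benzyl bromide, BrCc1ccccc1
Why: Double Williamson etherification of the two secondary alkoxides, accelerated by benzyl iodide formed in the flask; only O–H bonds are replaced, so both stereocenters are retained, and the trityl ether is stable to NaH.

Step 9
Reactants: 12 1-(benzyloxy)-4-[(3S,5S)-3,5-bis(benzyloxy)-6-(trityloxy)hexyl]-2-methoxybenzene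
Product: 13 (2S,4S)-2,4-bis(benzyloxy)-6-[4-(benzyloxy)-3-methoxyphenyl]hexan-1-ol
Conditions: TsOH·H2O (10 mol %), MeOH/CH2Cl2 (1:1), rt
Reagents that add atoms: none
Why: Acid-catalysed SN1 methanolysis of the trityl ether, driven by the stabilised triphenylmethyl cation, frees the primary C6 hydroxyl under conditions too mild to affect alkyl or aryl benzyl ethers.

Step 10
Reactants: 13 (2S,4S)-2,4-bis(benzyloxy)-6-[4-(benzyloxy)-3-methoxyphenyl]hexan-1-ol
Product: 14 (2S,4S)-2,4-bis(benzyloxy)-6-[4-(benzyloxy)-3-methoxyphenyl]hexanal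
Conditions: Dess–Martin periodinane (1.3 equiv), CH2Cl2, 0 °C → rt; used at once without chromatography
Reagents that add atoms: none
Why: Dess–Martin oxidation of the primary alcohol stops cleanly at the aldehyde under non-basic, near-neutral conditions, which should keep the epimerisable C5 center alpha to the new carbonyl intact, and the crude aldehyde is used at once for that reason.

Step 11
Reactants: 14 (2S,4S)-2,4-bis(benzyloxy)-6-[4-(benzyloxy)-3-methoxyphenyl]hexanal; 15 4-(benzyloxy)benzyl chloride
Product: 17 (2S,3S,5S)-3,5-bis(benzyloxy)-7-[4-(benzyloxy)-3-methoxyphenyl]-1-[4-(benzyloxy)phenyl]heptan-2-ol, via 4-(benzyloxy)benzylmagnesium chloride 16 (not isolated)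
Conditions: 15, Mg turnings (excess, activated), Et2O, 0 °C → rt, slow addition at high dilution, titrated; 14, MgBr2·OEt2 (2 equiv), CH2Cl2, −78 °C, then 16 (2.5 equiv) dropwise, −78 °C → −40 °C; aq NH4Cl
Reagents that add atoms: none
Why: Cram-chelate addition of a Grignard reagent to an alpha-alkoxy aldehyde: MgBr2 first ties the C6 carbonyl oxygen and the C5 benzyloxy oxygen of 14 into a rigid five-membered chelate, and the benzylic carbon of 16 then adds to C6, forming the C6–C7 bond. The closest known reaction type is the chelation-controlled addition of organomagnesium reagents to 2-benzyloxy aldehydes, which gives threo (1,2-syn) diol monoethers. No ring is closed. The new C6 stereocenter is controlled by the C5 center: in the chelate the C4 chain shields one face, so the nucleophile enters from the side of the C5 hydrogen and (5S) is translated into (6S). The step needs 1,2-syn facial selectivity, which the unhindered, basic benzyl ether on C5 secures; the C3 benzyloxy oxygen could reach the carbonyl only through a seven-membered chelate and so cannot compete, while a six-membered bridge between O3 and O5 is kept from stripping the carbonyl of its Lewis acid by the excess MgBr2·OEt2 and the non-coordinating solvent. Attack through the benzylic carbon is also needed, so 16 is formed slowly at high dilution and added at −78 °C to limit Wurtz homocoupling and reaction through the ortho position of ring B.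

Step 12
Reactants: 17 (2S,3S,5S)-3,5-bis(benzyloxy)-7-[4-(benzyloxy)-3-methoxyphenyl]-1-[4-(benzyloxy)phenyl]heptan-2-ol
Product: 18 (2S,3S,5S)-7-(4-hydroxy-3-methoxyphenyl)-1-(4-hydroxyphenyl)heptane-2,3,5-triol (CNP0232775.1)
Conditions: H2 (1 atm), 10% Pd/C, EtOAc/MeOH, rt
Reagents that add atoms: none
Why: Heterogeneous catalytic hydrogenolysis cleaves the two aryl benzyl ethers and the two alkyl benzyl ethers at their benzylic C–O bonds in one operation; the C3, C5 and C6 carbinol carbons are not benzylic, so their C–O bonds and configurations are retained and the last product is the target.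

Compound list
1 | dimethyl L-malate, dimethyl (S)-2-hydroxybutanedioate | COC(=O)C[C@H](O)C(=O)OC | starting material
2 | methyl (S)-3,4-dihydroxybutanoate | COC(=O)C[C@H](O)CO | intermediate
3 | methyl (S)-3-hydroxy-4-(trityloxy)butanoate | COC(=O)C[C@H](O)COC(c1ccccc1)(c1ccccc1)c1ccccc1 | intermediate
4 | (S)-3-hydroxy-N-methoxy-N-methyl-4-(trityloxy)butanamide | CON(C)C(=O)C[C@H](O)COC(c1ccccc1)(c1ccccc1)c1ccccc1 | intermediate
5 | homovanillyl alcohol, 4-(2-hydroxyethyl)-2-methoxyphenol | COc1cc(CCO)ccc1O | starting material
6 | 2-[4-(benzyloxy)-3-methoxyphenyl]ethanol | COc1cc(CCO)ccc1OCc1ccccc1 | intermediate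
7 | 1-(benzyloxy)-4-(2-bromoethyl)-2-methoxybenzene | COc1cc(CCBr)ccc1OCc1ccccc1 | intermediate
8 | 2-[4-(benzyloxy)-3-methoxyphenyl]ethylmagnesium bromide (formed in the flask) | COc1cc(CC[Mg]Br)ccc1OCc1ccccc1 | intermediate
9 | (S)-1-[4-(benzyloxy)-3-methoxyphenyl]-5-hydroxy-6-(trityloxy)hexan-3-one | COc1cc(CCC(=O)C[C@H](O)COC(c2ccccc2)(c2ccccc2)c2ccccc2)ccc1OCc1ccccc1 | intermediate
10 | O-diethylboryl derivative of 9 at the C5 oxygen, boron chelated to the C3 carbonyl (formed in the flask) | CCB(CC)O[C@H](COC(c1ccccc1)(c1ccccc1)c1ccccc1)CC(=O)CCc1ccc(OCc2ccccc2)c(OC)c1 | intermediate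
11 | (3S,5S)-1-[4-(benzyloxy)-3-methoxyphenyl]-6-(trityloxy)hexane-3,5-diol | COc1cc(CC[C@H](O)C[C@H](O)COC(c2ccccc2)(c2ccccc2)c2ccccc2)ccc1OCc1ccccc1 | intermediate
12 | 1-(benzyloxy)-4-[(3S,5S)-3,5-bis(benzyloxy)-6-(trityloxy)hexyl]-2-methoxybenzene | COc1cc(CC[C@H](OCc2ccccc2)C[C@H](OCc2ccccc2)COC(c2ccccc2)(c2ccccc2)c2ccccc2)ccc1OCc1ccccc1 | intermediate
13 | (2S,4S)-2,4-bis(benzyloxy)-6-[4-(benzyloxy)-3-methoxyphenyl]hexan-1-ol | COc1cc(CC[C@H](OCc2ccccc2)C[C@H](OCc2ccccc2)CO)ccc1OCc1ccccc1 | intermediate
14 | (2S,4S)-2,4-bis(benzyloxy)-6-[4-(benzyloxy)-3-methoxyphenyl]hexanal | COc1cc(CC[C@H](OCc2ccccc2)C[C@H](OCc2ccccc2)C=O)ccc1OCc1ccccc1 | intermediate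
15 | 4-(benzyloxy)benzyl chloride | ClCc1ccc(OCc2ccccc2)cc1 | starting material
16 | 4-(benzyloxy)benzylmagnesium chloride (formed in the flask) | Cl[Mg]Cc1ccc(OCc2ccccc2)cc1 | intermediate
17 | (2S,3S,5S)-3,5-bis(benzyloxy)-7-[4-(benzyloxy)-3-methoxyphenyl]-1-[4-(benzyloxy)phenyl]heptan-2-ol | COc1cc(CC[C@H](OCc2ccccc2)C[C@H](OCc2ccccc2)[C@@H](O)Cc2ccc(OCc3ccccc3)cc2)ccc1OCc1ccccc1 | intermediate
18 | (2S,3S,5S)-7-(4-hydroxy-3-methoxyphenyl)-1-(4-hydroxyphenyl)heptane-2,3,5-triol | COc1cc(CC[C@H](O)C[C@H](O)[C@@H](O)Cc2ccc(O)cc2)ccc1O | target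

Total step count: 12.
Longest linear sequence: 10 steps from dimethyl L-malate (steps 1–3 and 6–12); the ring A arm (steps 4–5) joins at step 6.

Steps most likely to fail

1. Step 11. Chelation may be incomplete, for example if ether solvent competes or magnesium is held between O3 and O5, so part of the aldehyde reacts through an open Felkin-type pathway and facial selectivity at C6 is eroded. The benzylic Grignard reagent may also be lost to Wurtz homocoupling during its formation or react through the ortho carbon of ring B. The fallback sets out from 14 and returns at 17. The addition of 16 is run without regard to selectivity, and the product is carried on as the mixture of 17 and its C6 epimer, (2R,3S,5S)-3,5-bis(benzyloxy)-7-[4-(benzyloxy)-3-methoxyphenyl]-1-[4-(benzyloxy)phenyl]heptan-2-ol F1. Oxidation of the mixture with Dess–Martin periodinane in CH2Cl2 converges both epimers on (3S,5S)-3,5-bis(benzyloxy)-7-[4-(benzyloxy)-3-methoxyphenyl]-1-[4-(benzyloxy)phenyl]heptan-2-one F2. Reduction of F2 with K[s-Bu3BH] in THF at −78 °C, a bulky non-chelating hydride that follows the polar Felkin–Anh model for alpha-alkoxy ketones, should give the 5,6-syn alcohol 17. C6 is then set by hydride delivery instead of by the C–C bond formation.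

2. Step 6. The magnesium alkoxide formed first may aggregate and slow the addition to the amide so that conversion stalls, and formation of the 2-arylethyl Grignard reagent may be eroded by Wurtz coupling or by elimination to the styrene. The fallback sets out from 7 and returns at 9, replacing the acyl substitution by a Corey–Seebach umpolung. Bromide 7 alkylates 2-lithio-1,3-dithiane (1,3-dithiane, n-BuLi, THF, −30 °C) to give 2-{2-[4-(benzyloxy)-3-methoxyphenyl]ethyl}-1,3-dithiane F3. Lithiation of F3 (n-BuLi, THF, −20 °C) and opening of commercial (S)-trityl glycidyl ether, C(OC(c1ccccc1)(c1ccccc1)c1ccccc1)[C@@H]1CO1, at its terminal carbon should give (S)-1-(2-{2-[4-(benzyloxy)-3-methoxyphenyl]ethyl}-1,3-dithian-2-yl)-3-(trityloxy)propan-2-ol F4. Removal of the dithiane with MeI and CaCO3 in aqueous MeCN then reveals ketone 9. The C–O bond at the epoxide stereocenter is not broken, so C5 has the same configuration as from malate.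

3. Step 3. The magnesium alkoxide beta to the ester may eliminate to the unsaturated amide, or the aminolysis may stall on the alkoxide-bearing substrate. The fallback sets out from 3 and returns at 4, replacing direct aminolysis by hydrolysis and coupling. Saponification with LiOH in THF/H2O at 0 °C gives (S)-3-hydroxy-4-(trityloxy)butanoic acid F5, which is coupled with MeNH(OMe)·HCl using EDC·HCl, HOBt and N-methylmorpholine in CH2Cl2 to give 4.

Further compounds
F1 | step 11 | (2R,3S,5S)-3,5-bis(benzyloxy)-7-[4-(benzyloxy)-3-methoxyphenyl]-1-[4-(benzyloxy)phenyl]heptan-2-ol | COc1cc(CC[C@H](OCc2ccccc2)C[C@H](OCc2ccccc2)[C@H](O)Cc2ccc(OCc3ccccc3)cc2)ccc1OCc1ccccc1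
F2 | step 11 | (3S,5S)-3,5-bis(benzyloxy)-7-[4-(benzyloxy)-3-methoxyphenyl]-1-[4-(benzyloxy)phenyl]heptan-2-one | COc1cc(CC[C@H](OCc2ccccc2)C[C@H](OCc2ccccc2)C(=O)Cc2ccc(OCc3ccccc3)cc2)ccc1OCc1ccccc1
F3 | step 6 | 2-{2-[4-(benzyloxy)-3-methoxyphenyl]ethyl}-1,3-dithiane | COc1cc(CCC2SCCCS2)ccc1OCc1ccccc1
F4 | step 6 | (S)-1-(2-{2-[4-(benzyloxy)-3-methoxyphenyl]ethyl}-1,3-dithian-2-yl)-3-(trityloxy)propan-2-ol | COc1cc(CCC2(C[C@H](O)COC(c3ccccc3)(c3ccccc3)c3ccccc3)SCCCS2)ccc1OCc1ccccc1
F5 | step 3 | (S)-3-hydroxy-4-(trityloxy)butanoic acid | OC(=O)C[C@H](O)COC(c1ccccc1)(c1ccccc1)c1ccccc1
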